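A direct plan would cut the Ar–O–Ar bond between two finished arenes. Ring-B iodide A1 and ring-A phenol A2 would be joined late by a Cu-catalysed Ullmann coupling to the tri-MOM diaryl ether A3, and acid would then free the three phenols.
Weakest step, the Ullmann coupling: the C–I carbon of A1 would lie between two alkoxy groups on an electron-rich ring, and the OH of A2 would be ortho to an ester, chelated and poorly nucleophilic. The whole convergence would hang on a doubly hindered, electronically mismatched C–O coupling near 105 °C, with reductive loss of iodine as the easy exit.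
Second, the run-up to both partners: A1 would cost six one-substituent-at-a-time operations from hydroquinone A4, the last a lithiation beside the doubly activated benzylic/allylic CH2 of the prenyl group. Ring A would be assembled from acyclic esters by acylating a dianion with an enolisable malonyl chloride, only to reach methyl 2,4,6-trihydroxybenzoate A5, which can be bought.
Third, the protecting-group end game: three MOM groups would go on and off without building anything. Their removal in warm aqueous HCl/MeOH would expose the trisubstituted prenyl alkene to Markovnikov addition of water, methanol or HCl in the very last step.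

**Retrosynthetic overview**
1. Numbering: ring A = C1 (CO2Me), C2 (OH), C4 (OH), C6 (O-aryl); ring B = C1' (O), C2' (OH), C3' (OMe), C4' (H), C5' (prenyl), C6' (OMe).
2. Last disconnection, C5'–CH2: the prenyl group stands para to the only free OH of ring B (C2'–OH), and both ortho positions of that OH (C1', C3') carry oxygen. So 20 ⇒ aryl prenyl ether 17 by a para-Claisen–Cope shift, and the prenyl group serves as its own protecting group for O-2'.
3. Key disconnection, C1–C2 and C5–C6 of ring A: the alternating C2–OH/C4–OH/C6–OAr pattern around the C1 ester is an acetoacetate C4 unit plus an O–C≡C–CO2Me unit. So 17 ⇒ 3-aryloxypropiolate 11 + 1-methoxy-1,3-bis(silyloxy)diene 14 by a [4+2] benzannulation; ring A is grown on the ether oxygen and no C–O bond is ever made between two arenes.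
4. 11 ⇒ mono-prenyl ether 5 of the C2v-symmetric 3,6-dimethoxycatechol 3, which holds the four contiguous oxygens C6'/C1'/C2'/C3'. The symmetry removes all ring-B regiochemistry, and the O–C6 bond is made on a linear C2 electrophile that ignores the two ortho groups.
5. Ring order: ring B is bought as an arene and ring A closes in step 8. The design needs no hindered coupling, no protecting group and no acid once the prenyl group is in place.

Key step: step 8

Assumption: The target has no stereocentre and no stereogenic double bond, so the demand for a single enantiomer is met by the correct constitution alone.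

**Route**

Step 1
Reactants: 1 2,5-dimethoxyphenol
Product: 2 2-hydroxy-3,6-dimethoxybenzaldehyde
Conditions: MgCl2, Et3N, (CH2O)n, MeCN, reflux; 1 M HCl
Reagents that add atoms: paraformaldehyde (reacts as formaldehyde), C=O
Why: Casnati–Skattebøl ortho-formylation, in which the magnesium phenoxide delivers formaldehyde to the only free ortho position and a second formaldehyde oxidises the benzylic alkoxide by hydride transfer, so the site of the fourth ring-B oxygen is marked without a protecting group.

Step 2
Reactants: 2 2-hydroxy-3,6-dimethoxybenzaldehyde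
Product: 3 3,6-dimethoxybenzene-1,2-diol
Conditions: 30% H2O2 (1.1 equiv), aq. NaOH, THF, 0 °C → rt, N2; then HCl
Reagents that add atoms: hydrogen peroxide, OO
Why: Dakin oxidation, in which hydroperoxide adds to the ortho-hydroxy aldehyde, the electron-rich aryl group migrates to oxygen and the formate is hydrolysed in situ, giving the C2v-symmetric catechol with the four contiguous oxygens of ring B.

Step 3
Reactants: 3 3,6-dimethoxybenzene-1,2-diol; 4 prenyl bromide (1-bromo-3-methylbut-2-ene)
Product: 5 3,6-dimethoxy-2-[(3-methylbut-2-en-1-yl)oxy]phenol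
Conditions: K2CO3 (1.0 equiv), 4 (1.0 equiv), acetone, rt, N2
Reagents that add atoms: none
Why: Williamson mono-alkylation, in which the two OH groups of 3 are equivalent, so only mono versus bis selectivity is needed; this is secured by one equivalent of base and bromide and by the lower acidity of the hydrogen-bonded, more hindered OH of 5.

Step 4
Reactants: 5 3,6-dimethoxy-2-[(3-methylbut-2-en-1-yl)oxy]phenol; 6 trichloroethylene
Product: 8 2-{[(E)-1,2-dichloroethenyl]oxy}-1,4-dimethoxy-3-[(3-methylbut-2-en-1-yl)oxy]benzene, via dichloroacetylene 7 (not isolated)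
Conditions: K2CO3, DMF, 70 °C
Reagents that add atoms: none
Why: Known synthesis of aryl (E)-1,2-dichlorovinyl ethers, in which base turns 6 into dichloroacetylene in situ and the phenoxide adds to it in anti fashion; the electrophile is a linear two-carbon unit, so the two ortho substituents of 5 should not hinder formation of the O–C6 bond.

Step 5
Reactants: 8 2-{[(E)-1,2-dichloroethenyl]oxy}-1,4-dimethoxy-3-[(3-methylbut-2-en-1-yl)oxy]benzene
Product: 11 methyl 3-{3,6-dimethoxy-2-[(3-methylbut-2-en-1-yl)oxy]phenoxy}prop-2-ynoate, via chloroalkynyl ether 9 (not isolated), via lithium aryloxyacetylide 10 (not isolated)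
Conditions: n-BuLi (2.2 equiv), THF, –78 → –40 °C; ClCO2Me, –78 → 0 °C; Et3N-deactivated silica
Reagents that add atoms: methyl chloroformate, COC(=O)Cl
Why: Dichlorovinyl-ether route to ynol ethers, in which elimination of HCl gives 9, Cl/Li exchange gives 10 and C-acylation by the chloroformate gives the push–pull ynoate, all at or below –40 °C, where neither the aryl prenyl ether nor the ring C–H bonds should be metalated.

Step 6
Reactants: 12 methyl acetoacetate
Product: 13 methyl 3-(trimethylsilyloxy)but-2-enoate (E/Z mixture)
Conditions: TMSCl, Et3N, hexane, rt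
Reagents that add atoms: chlorotrimethylsilane, C[Si](C)(C)Cl
Why: O-silylation of the β-keto ester enol under soft enolisation; the alkene geometry is of no consequence because it vanishes in ring A.

Step 7
Reactants: 13 methyl 3-(trimethylsilyloxy)but-2-enoate
Product: 14 1-methoxy-1,3-bis(trimethylsilyloxy)buta-1,3-diene (Chan's diene)
Conditions: LDA, THF, –78 °C; TMSCl, –78 → 0 °C
Reagents that add atoms: chlorotrimethylsilane, C[Si](C)(C)Cl
Why: Kinetic γ-deprotonation of the vinylogous ester and O-silylation of the dienolate, the standard preparation of this masked acetoacetate dianion.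

Step 8
Reactants: 11 methyl 3-{3,6-dimethoxy-2-[(3-methylbut-2-en-1-yl)oxy]phenoxy}prop-2-ynoate; 14 1-methoxy-1,3-bis(trimethylsilyloxy)buta-1,3-diene
Product: 17 methyl 2-{3,6-dimethoxy-2-[(3-methylbut-2-en-1-yl)oxy]phenoxy}-4,6-dihydroxybenzoate, via cycloadduct 15 (not isolated), via bis-silyl ether 16 (not isolated)
Conditions: 14 (3 equiv), toluene, 115 °C, sealed tube, Ar; then MeOH, cat. citric acid, rt
Reagents that add atoms: none
Why: Proposed new method: alkyne 11 is a push–pull dienophile whose aryloxy-bearing carbon (future C6) is the electrophilic and whose ester-bearing carbon (future C1) is the nucleophilic terminus, and diene 14 has its most nucleophilic site at the C4 methylene and its acceptor site at the ketene-acetal carbon C1, so a concerted but strongly asynchronous [4+2] cycloaddition should form C5–C6 first and C1–C2 second, in this orientation only. The closest known reaction type is the thermal Diels–Alder benzannulation of 1-alkoxy-1,3-bis(silyloxy)buta-1,3-dienes with 3-alkyl-, 3-silyl- and 3-halopropiolates, which gives 6-substituted 2,4-dihydroxybenzoates with the same regiochemistry; a 3-aryloxypropiolate has not been used in it, and its donor group is expected to slow the reaction but to sharpen the polarisation. Ring A closes as an unstrained six-membered carbocycle in an intermolecular [4+2] mode, and cycloadduct 15 aromatises by 1,4-elimination of methanol from C2 and C5, whereas the aryloxy group stands on an sp2 carbon and has no elimination path, so the ether oxygen is kept. The only new stereocentre (C2 of 15, racemic) is erased on aromatisation, so nothing has to be controlled. The step needs chemoselectivity for the electron-poor alkyne over the electron-rich prenyl alkene, which the nucleophilic diene secures, and survival of the aryl prenyl ether, which rearranges only well above 115 °C and would in any case move towards 20. Methanol with a trace of citric acid then cleaves the two aryl silyl ethers of 16 without touching the prenyl ether.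

Step 9
Reactants: 17 methyl 2-{3,6-dimethoxy-2-[(3-methylbut-2-en-1-yl)oxy]phenoxy}-4,6-dihydroxybenzoate
Product: 20 methyl 2,4-dihydroxy-6-[2-hydroxy-3,6-dimethoxy-5-(3-methylbut-2-en-1-yl)phenoxy]benzoate, via ortho-dienone 18 (not isolated), via para-dienone 19 (not isolated)
Conditions: PhNEt2, 190 °C, sealed tube, Ar
Reagents that add atoms: none
Why: Aromatic para-Claisen–Cope rearrangement, in which the first [3,3] shift from O-2' can only reach the blocked ortho carbons C3' (shown as 18) or C1', the non-enolisable ortho-dienone passes the inverted 1,1-dimethylallyl group on to C5' by a second [3,3] shift from either position, the double inversion restores the linear prenyl group, tautomerisation of 19 frees C2'–OH, and the basic solvent suppresses acid-catalysed ionisation of the ether; no stereocentre remains.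

**Compound list**
1 | 2,5-dimethoxyphenol | COc1ccc(OC)c(O)c1 | starting material
2 | 2-hydroxy-3,6-dimethoxybenzaldehyde | O=Cc1c(O)c(OC)ccc1OC | intermediate
3 | 3,6-dimethoxybenzene-1,2-diol | COc1ccc(OC)c(O)c1O | intermediate
4 | prenyl bromide | CC(C)=CCBr | starting material
5 | 3,6-dimethoxy-2-[(3-methylbut-2-en-1-yl)oxy]phenol | COc1ccc(OC)c(OCC=C(C)C)c1O | intermediate
6 | trichloroethylene | ClC=C(Cl)Cl | starting material
7 | dichloroacetylene (not isolated) | ClC#CCl | intermediate
8 | 2-{[(E)-1,2-dichloroethenyl]oxy}-1,4-dimethoxy-3-[(3-methylbut-2-en-1-yl)oxy]benzene | COc1ccc(OC)c(OCC=C(C)C)c1O/C(Cl)=C\Cl | intermediate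
9 | chloroalkynyl ether (not isolated) | COc1ccc(OC)c(OCC=C(C)C)c1OC#CCl | intermediate
10 | lithium aryloxyacetylide (not isolated) | COc1ccc(OC)c(OCC=C(C)C)c1OC#C[Li] | intermediate
11 | methyl 3-{3,6-dimethoxy-2-[(3-methylbut-2-en-1-yl)oxy]phenoxy}prop-2-ynoate | COC(=O)C#COc1c(OC)ccc(OC)c1OCC=C(C)C | intermediate
12 | methyl acetoacetate | CC(=O)CC(=O)OC | starting material
13 | methyl 3-(trimethylsilyloxy)but-2-enoate (E/Z mixture) | COC(=O)C=C(C)O[Si](C)(C)C | intermediate
14 | 1-methoxy-1,3-bis(trimethylsilyloxy)buta-1,3-diene (geometry at C1=C2 not defined) | COC(O[Si](C)(C)C)=CC(=C)O[Si](C)(C)C | intermediate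
15 | [4+2] cycloadduct, cyclohexa-1,4-diene (racemic, not isolated) | COC(=O)C1=C(Oc2c(OC)ccc(OC)c2OCC=C(C)C)CC(O[Si](C)(C)C)=CC1(OC)O[Si](C)(C)C | intermediate
16 | bis(trimethylsilyl) ether of 17 (not isolated) | COC(=O)c1c(O[Si](C)(C)C)cc(O[Si](C)(C)C)cc1Oc1c(OC)ccc(OC)c1OCC=C(C)C | intermediate
17 | methyl 2-{3,6-dimethoxy-2-[(3-methylbut-2-en-1-yl)oxy]phenoxy}-4,6-dihydroxybenzoate | COC(=O)c1c(O)cc(O)cc1Oc1c(OC)ccc(OC)c1OCC=C(C)C | intermediate
18 | ortho-dienone with the 1,1-dimethylallyl group at C3' (racemic, not isolated) | COC(=O)c1c(O)cc(O)cc1OC1=C(OC)C=CC(OC)(C(C)(C)C=C)C1=O | intermediate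
19 | para-dienone with the prenyl group at C5' (racemic, not isolated) | COC(=O)c1c(O)cc(O)cc1OC1=C(OC)C(CC=C(C)C)C=C(OC)C1=O | intermediate
20 | methyl 2,4-dihydroxy-6-[2-hydroxy-3,6-dimethoxy-5-(3-methylbut-2-en-1-yl)phenoxy]benzoate (achiral) | COC(=O)c1c(O)cc(O)cc1Oc1c(O)c(OC)cc(CC=C(C)C)c1OC | target

**Totals**
Total steps: 9.
Longest linear sequence: 7 (steps 1, 2, 3, 4, 5, 8, 9); steps 6 and 7 form the short second branch.

**Steps most likely to fail**

1. Step 8 (bears the label).
   - What may go wrong: the aryloxy donor may make the alkyne so poor a dienophile that thermal silyl migration and decay of the diene outrun the cycloaddition. The addition may stop after the first C–C bond without ring closure. Traces of water may hydrate the ynol ether.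
   - Fallback (known chemistry): this sets out from phenol 5 and returns at 17. Ring A is brought in as an arene, with the polarity of the direct plan reversed. 2,4,6-Trihydroxybenzoic acid F1 would be condensed with acetone (TFAA, TFA) to 5,7-dihydroxy-2,2-dimethyl-4H-1,3-benzodioxin-4-one F2. F2 would be silylated at the non-chelated 7-OH (TIPSCl, imidazole) to the 7-silyl ether F3, and triflated at the 5-OH (Tf2O, pyridine) to the aryl triflate F4. A Pd-catalysed C–O coupling of Buchwald–Hartwig type (Pd2(dba)3, t-BuXPhos, K3PO4, toluene, 100 °C) would join the electron-poor, singly ortho-substituted F4 to the electron-rich phenol 5, giving the diaryl ether F5. TBAF would give the 7-phenol F6, and K2CO3/MeOH would open the dioxinone to the methyl ester and the free ortho-OH, which is 17.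

2. Step 9.
   - What may go wrong: heterolytic loss of the prenyl group, or its intermolecular transfer to the nucleophilic ring A, may replace the concerted double [3,3] shift. The freed C2'–OH may lactonise onto the ester with loss of methanol at 190 °C.
   - Fallback: this sets out from dichlorovinyl ether 8 and returns at 20. The sigmatropic shift is moved to a substrate that has no acidic OH, no ester and no second ring. Heating 8 (PhNEt2, 190 °C) would give 2-[(E)-1,2-dichloroethenyloxy]-3,6-dimethoxy-4-(3-methylbut-2-en-1-yl)phenol F7. n-BuLi (3.3 equiv) followed by ClCO2Me (2.2 equiv) would give, in one flask, the ynoate capped at O-2' as a methyl carbonate F8. Cycloaddition with 14 as in step 8 would give the O-2' methyl carbonate of the target F9. K2CO3/MeOH at rt would then release 20.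

3. Step 5.
   - What may go wrong: deprotonation at the allylic OCH2 with Wittig rearrangement, or ring lithiation, may compete with the elimination and exchange sequence. The push–pull alkyne may be hydrated during isolation.
   - Fallback: this sets out from phenol 5, returns at 11, and replaces steps 4 and 5 without any alkyllithium. Vinylic substitution by addition–elimination of 5 on methyl 3,3-dichloroacrylate F10 (K2CO3, DMF, rt) would give the bench-stable methyl 3-aryloxy-3-chloroacrylate F11. Dehydrochlorination with the non-nucleophilic base KHMDS (THF, –78 °C) would then give 11 just before use.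

**Further compounds**
F1 | step 8 | 2,4,6-trihydroxybenzoic acid | OC(=O)c1c(O)cc(O)cc1O
F2 | step 8 | 5,7-dihydroxy-2,2-dimethyl-4H-1,3-benzodioxin-4-one | CC1(C)OC(=O)c2c(O)cc(O)cc2O1
F3 | step 8 | 5-hydroxy-2,2-dimethyl-7-(triisopropylsilyloxy)-4H-1,3-benzodioxin-4-one | CC1(C)OC(=O)c2c(O)cc(O[Si](C(C)C)(C(C)C)C(C)C)cc2O1
F4 | step 8 | 2,2-dimethyl-4-oxo-7-(triisopropylsilyloxy)-4H-1,3-benzodioxin-5-yl trifluoromethanesulfonate | CC1(C)OC(=O)c2c(OS(=O)(=O)C(F)(F)F)cc(O[Si](C(C)C)(C(C)C)C(C)C)cc2O1
F5 | step 8 | 5-{3,6-dimethoxy-2-[(3-methylbut-2-en-1-yl)oxy]phenoxy}-2,2-dimethyl-7-(triisopropylsilyloxy)-4H-1,3-benzodioxin-4-one | CC1(C)OC(=O)c2c(Oc3c(OC)ccc(OC)c3OCC=C(C)C)cc(O[Si](C(C)C)(C(C)C)C(C)C)cc2O1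
F6 | step 8 | 5-{3,6-dimethoxy-2-[(3-methylbut-2-en-1-yl)oxy]phenoxy}-7-hydroxy-2,2-dimethyl-4H-1,3-benzodioxin-4-one | CC1(C)OC(=O)c2c(Oc3c(OC)ccc(OC)c3OCC=C(C)C)cc(O)cc2O1
F7 | step 9 | 2-[(E)-1,2-dichloroethenyloxy]-3,6-dimethoxy-4-(3-methylbut-2-en-1-yl)phenol | COc1cc(CC=C(C)C)c(OC)c(O/C(Cl)=C\Cl)c1O
F8 | step 9 | methyl 3-{3,6-dimethoxy-2-[(methoxycarbonyl)oxy]-5-(3-methylbut-2-en-1-yl)phenoxy}prop-2-ynoate | COC(=O)C#COc1c(OC(=O)OC)c(OC)cc(CC=C(C)C)c1OC
F9 | step 9 | methyl 2-{3,6-dimethoxy-2-[(methoxycarbonyl)oxy]-5-(3-methylbut-2-en-1-yl)phenoxy}-4,6-dihydroxybenzoate | COC(=O)c1c(O)cc(O)cc1Oc1c(OC(=O)OC)c(OC)cc(CC=C(C)C)c1OC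
F10 | step 5 | methyl 3,3-dichloroacrylate | COC(=O)C=C(Cl)Cl
F11 | step 5 | methyl 3-chloro-3-{3,6-dimethoxy-2-[(3-methylbut-2-en-1-yl)oxy]phenoxy}prop-2-enoate (E/Z mixture) | COC(=O)C=C(Cl)Oc1c(OC)ccc(OC)c1OCC=C(C)C
A1 | direct plan | 1-iodo-2-(methoxymethoxy)-3,6-dimethoxy-5-(3-methylbut-2-en-1-yl)benzene | COCOc1c(OC)cc(CC=C(C)C)c(OC)c1I
A2 | direct plan | methyl 2-hydroxy-4,6-bis(methoxymethoxy)benzoate | COC(=O)c1c(O)cc(OCOC)cc1OCOC
A3 | direct plan | methyl 2-[2-(methoxymethoxy)-3,6-dimethoxy-5-(3-methylbut-2-en-1-yl)phenoxy]-4,6-bis(methoxymethoxy)benzoate | COC(=O)c1c(OCOC)cc(OCOC)cc1Oc1c(OCOC)c(OC)cc(CC=C(C)C)c1OC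
A4 | direct plan | hydroquinone | Oc1ccc(O)cc1
A5 | direct plan | methyl 2,4,6-trihydroxybenzoate | COC(=O)c1c(O)cc(O)cc1O
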